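## Retrosynthetic overview

1. The ten-membered ring is closed last, between the methylidene-bearing ring carbon and its CH2 neighbour, by intramolecular B-alkyl Suzuki coupling of an acyclic alkenyl triflate that already carries the finished cyclobutane; the acid comes from its methyl ester.
2. That chain (methyl ketone, terminal alkyne, two stereocentres) comes from Eschenmoser–Tanabe opening of a cis-4,6-disubstituted 2,3-epoxycyclohexanone; the six-membered ring is a temporary template that fixes the 1,3-relationship.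
3. The template comes from an organocatalytic Michael/aldol annulation of 5-methylhex-4-enal with but-3-en-2-one, then α′-alkylation with a cyclobutylethyl iodide.
4. The cyclobutane comes from ring contraction (Wolff 1,2-shift, ketene captured by MeLi) of a 2,2,3-trisubstituted cyclopentanone made by a three-component coupling on 2-methylcyclopent-2-enone.
5. Ring order: cyclobutane (from the five-membered ring), then the six-membered template (built, then cleaved), then the ten-membered ring.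

Assumption: for the chiral catalysts of steps 1 and 7 the enantiomer that gives the drawn configuration is used, should the sense of induction on these exact substrates differ from the usual models.

## Route

Step 1
Reactants: 1 2-methylcyclopent-2-en-1-one; 2 vinylmagnesium bromide; 3 methyl bromoacetate
Product: 5 methyl 2-[(1S,5S)-1-methyl-2-oxo-5-vinylcyclopentyl]acetate, via magnesium enolate 4 (not isolated)
Conditions: CuBr·SMe2 (5 mol %), Josiphos-type ferrocenyl diphosphine (6 mol %), 2 (1.3 equiv), t-BuOMe, −78 °C; then 3, DMPU, −78 → 0 °C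
Reagents that add atoms: none
Why: Copper-catalysed asymmetric conjugate addition of the vinyl Grignard reagent sets C5 under ligand control, and the magnesium enolate is C-alkylated anti to the new vinyl group, so CH2CO2Me ends trans and methyl cis to vinyl at the quaternary centre (three-component conjugate addition–enolate alkylation).

Step 2
Reactants: 5 methyl 2-[(1S,5S)-1-methyl-2-oxo-5-vinylcyclopentyl]acetate
Product: 7 methyl 2-[(1S,5S)-3-diazo-1-methyl-2-oxo-5-vinylcyclopentyl]acetate, via trifluoroacetyl ketone 6 (not isolated)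
Conditions: LiN(SiMe3)2, THF, −78 °C; CF3CO2CH2CF3; then MsN3, Et3N, H2O, MeCN, 25 °C
Reagents that add atoms: 2,2,2-trifluoroethyl trifluoroacetate (O=C(OCC(F)(F)F)C(F)(F)F); methanesulfonyl azide (CS(=O)(=O)N=[N+]=[N-])
Why: Detrifluoroacetylative (Danheiser) diazo transfer; the ketone can enolise only toward C3 because the other α-carbon is quaternary, so the diazo group is placed regiospecifically and no stereocentre is touched.

Step 3
Reactants: 7 methyl 2-[(1S,5S)-3-diazo-1-methyl-2-oxo-5-vinylcyclopentyl]acetate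
Product: 10 methyl 2-[(1S,2S,4S)-2-acetyl-1-methyl-4-vinylcyclobutyl]acetate, via cyclobutylidene ketene 8 (not isolated), via lithium enolate 9 (not isolated)
Conditions: hν (300–350 nm), THF, −78 °C; then MeLi (1.05 equiv), −78 °C; H2O; then K2CO3, MeOH, 25 °C
Reagents that add atoms: methyllithium ([Li]C)
Why: Proposed new method: photolysis expels N2 and the quaternary carbon migrates with retention from the carbonyl carbon to the carbene carbon (Wolff 1,2-shift, contracting the cyclopentanone to a cyclobutylidene ketene); instead of the usual O- or N-nucleophile, one equivalent of MeLi is added at −78 °C, where the ketene carbon is far more electrophilic than the ester and the resulting lithium enolate cannot over-add, so protonation gives the methyl ketone directly, and K2CO3/MeOH equilibrates the only epimerisable centre to the isomer with acetyl trans to the larger CH2CO2Me arm and 1,3-cis to the vinyl group; the closest known chemistry is the Wolff ring contraction of 2-diazocycloalkanones with alcohol, amine or thiol capture and the addition of organolithium reagents to isolated ketenes.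

Step 4
Reactants: 10 methyl 2-[(1S,2S,4S)-2-acetyl-1-methyl-4-vinylcyclobutyl]acetate
Product: 11 methyl 2-[(1S,2R,4S)-1-methyl-2-(prop-1-en-2-yl)-4-vinylcyclobutyl]acetate
Conditions: Ph3PCH3Br, KOtBu, THF, 0 → 40 °C
Reagents that add atoms: methylenetriphenylphosphorane, made in the flask ([CH2-][P+](c1ccccc1)(c1ccccc1)c1ccccc1)
Why: Wittig methylenation turns the acetyl group into the isopropenyl group; the α-centre is already in its thermodynamically preferred configuration and the ester is inert to the ylide.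

Step 5
Reactants: 11 methyl 2-[(1S,2R,4S)-1-methyl-2-(prop-1-en-2-yl)-4-vinylcyclobutyl]acetate
Product: 12 2-[(1S,2R,4S)-1-methyl-2-(prop-1-en-2-yl)-4-vinylcyclobutyl]ethan-1-ol
Conditions: LiAlH4, Et2O, 0 °C
Reagents that add atoms: none
Why: Hydride reduction of the ester to the primary alcohol; the unactivated alkenes and the stereocentres are untouched.

Step 6
Reactants: 12 2-[(1S,2R,4S)-1-methyl-2-(prop-1-en-2-yl)-4-vinylcyclobutyl]ethan-1-ol
Product: 13 (1S,2R,4S)-1-(2-iodoethyl)-1-methyl-2-(prop-1-en-2-yl)-4-vinylcyclobutane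
Conditions: I2, PPh3, imidazole, CH2Cl2, 0 → 25 °C
Reagents that add atoms: iodine (II)
Why: Appel-type iodination by SN2 at a CH2 group, so no stereocentre is involved.

Step 7
Reactants: 14 5-methylhex-4-enal; 15 but-3-en-2-one
Product: 17 (4S)-4-(3-methylbut-2-en-1-yl)cyclohex-2-en-1-one, via Michael adduct 16 (not isolated)
Conditions: (S)-α,α-diphenylprolinol trimethylsilyl ether (5 mol %), ethyl 3,4-dihydroxybenzoate (20 mol %), neat, 4 °C; then LiOH, iPrOH, 25 °C
Reagents that add atoms: none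
Why: Enamine (Hayashi–Jørgensen type) Michael addition, with one enamine face shielded by the diarylsilyloxymethyl group, sets the stereocentre, and intramolecular aldol condensation (Robinson-type annulation) closes the cyclohexenone without touching it.

Step 8
Reactants: 17 (4S)-4-(3-methylbut-2-en-1-yl)cyclohex-2-en-1-one; 13 (1S,2R,4S)-1-(2-iodoethyl)-1-methyl-2-(prop-1-en-2-yl)-4-vinylcyclobutane
Product: 19 (4R,6S)-4-(3-methylbut-2-en-1-yl)-6-{2-[(1S,2R,4S)-1-methyl-2-(prop-1-en-2-yl)-4-vinylcyclobutyl]ethyl}cyclohex-2-en-1-one, via trans epimer 18 (not isolated)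
Conditions: LiN(iPr)2, THF, −78 °C; 13, DMPU, −78 → −10 °C; then NaOMe, MeOH, −20 °C (brief)
Reagents that add atoms: none
Why: Kinetic α′-deprotonation gives the cross-conjugated dienolate, which is alkylated by the primary iodide (SN2), and brief methoxide treatment epimerises C6 to the diequatorial cis-4,6 isomer, so C6 follows from the catalyst-set C4 centre (enolate alkylation under thermodynamic stereocontrol).

Step 9
Reactants: 19 (4R,6S)-4-(3-methylbut-2-en-1-yl)-6-{2-[(1S,2R,4S)-1-methyl-2-(prop-1-en-2-yl)-4-vinylcyclobutyl]ethyl}cyclohex-2-en-1-one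
Product: 20 (1S,3S,5R,6S)-5-(3-methylbut-2-en-1-yl)-3-{2-[(1S,2R,4S)-1-methyl-2-(prop-1-en-2-yl)-4-vinylcyclobutyl]ethyl}-7-oxabicyclo[4.1.0]heptan-2-one
Conditions: H2O2 (30 % aq.), NaOH, MeOH, 0 → 25 °C
Reagents that add atoms: hydrogen peroxide (OO)
Why: Weitz–Scheffer nucleophilic epoxidation attacks only the electron-poor enone double bond (anti to the ring substituents) and leaves the isolated alkenes alone, while the basic medium keeps the α-carbon epimerisable so residual trans material converges on the same diequatorial epoxy ketone.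

Step 10
Reactants: 20 (1S,3S,5R,6S)-5-(3-methylbut-2-en-1-yl)-3-{2-[(1S,2R,4S)-1-methyl-2-(prop-1-en-2-yl)-4-vinylcyclobutyl]ethyl}-7-oxabicyclo[4.1.0]heptan-2-one
Product: 22 (2R,4S)-4-ethynyl-2-(3-methylbut-2-en-1-yl)-6-[(1S,2R,4S)-1-methyl-2-(prop-1-en-2-yl)-4-vinylcyclobutyl]hexanal, via tosylhydrazone 21 (not isolated)
Conditions: TsNHNH2 (1.0 equiv), AcOH/CH2Cl2, −20 → 25 °C
Reagents that add atoms: p-toluenesulfonyl hydrazide (Cc1ccc(cc1)S(=O)(=O)NN)
Why: Eschenmoser–Tanabe fragmentation; the tosylhydrazone of the α,β-epoxy ketone collapses with loss of N2 and sulfinate, cleaving the former enone Cα–Cβ bond to give the aldehyde and the terminal alkyne, and both side-chain stereocentres lie outside the bonds that change.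

Step 11
Reactants: 22 (2R,4S)-4-ethynyl-2-(3-methylbut-2-en-1-yl)-6-[(1S,2R,4S)-1-methyl-2-(prop-1-en-2-yl)-4-vinylcyclobutyl]hexanal
Product: 23 (3R,5S)-3-(3-methylbut-2-en-1-yl)-5-{2-[(1S,2R,4S)-1-methyl-2-(prop-1-en-2-yl)-4-vinylcyclobutyl]ethyl}hept-6-yn-2-ol (both C2 epimers)
Conditions: MeMgBr (1.3 equiv), THF, −78 → 0 °C
Reagents that add atoms: methylmagnesium bromide (C[Mg]Br)
Why: Grignard addition to the aldehyde at low temperature; the new carbinol centre is a mixture but is removed in step 12.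

Step 12
Reactants: 23 (3R,5S)-3-(3-methylbut-2-en-1-yl)-5-{2-[(1S,2R,4S)-1-methyl-2-(prop-1-en-2-yl)-4-vinylcyclobutyl]ethyl}hept-6-yn-2-ol
Product: 24 (3R,5S)-3-(3-methylbut-2-en-1-yl)-5-{2-[(1S,2R,4S)-1-methyl-2-(prop-1-en-2-yl)-4-vinylcyclobutyl]ethyl}hept-6-yn-2-one
Conditions: Dess–Martin periodinane, CH2Cl2, 25 °C
Reagents that add atoms: none
Why: Dess–Martin oxidation gives the methyl ketone under non-basic conditions, so the adjacent stereocentre does not epimerise.

Step 13
Reactants: 24 (3R,5S)-3-(3-methylbut-2-en-1-yl)-5-{2-[(1S,2R,4S)-1-methyl-2-(prop-1-en-2-yl)-4-vinylcyclobutyl]ethyl}hept-6-yn-2-one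
Product: 25 methyl (3S,5R)-5-acetyl-8-methyl-2-methylidene-3-{2-[(1S,2R,4S)-1-methyl-2-(prop-1-en-2-yl)-4-vinylcyclobutyl]ethyl}non-7-enoate
Conditions: Pd(OAc)2 (1 mol %), 2-pyridyldiphenylphosphine, MeSO3H (cat.), CO (10 bar), MeOH, 45 °C
Reagents that add atoms: carbon monoxide ([C-]#[O+]); methanol (CO)
Why: Palladium-hydride Markovnikov (branched-selective) methoxycarbonylation of the terminal alkyne gives the 2-substituted acrylate; unactivated alkenes and the ketone react far more slowly.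

Step 14
Reactants: 25 methyl (3S,5R)-5-acetyl-8-methyl-2-methylidene-3-{2-[(1S,2R,4S)-1-methyl-2-(prop-1-en-2-yl)-4-vinylcyclobutyl]ethyl}non-7-enoate
Product: 26 methyl (3S,5R)-8-methyl-2-methylidene-3-{2-[(1S,2R,4S)-1-methyl-2-(prop-1-en-2-yl)-4-vinylcyclobutyl]ethyl}-5-{1-[(trifluoromethanesulfonyl)oxy]ethenyl}non-7-enoate
Conditions: KN(SiMe3)2, THF, −78 °C; PhNTf2, −78 → 0 °C
Reagents that add atoms: N-phenylbis(trifluoromethanesulfonimide) (O=S(=O)(N(c1ccccc1)S(=O)(=O)C(F)(F)F)C(F)(F)F)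
Why: Kinetic deprotonation at the methyl group (not at the tertiary α-carbon) and O-triflation give the 1,1-disubstituted alkenyl triflate that already holds the future exocyclic methylene carbon.

Step 15
Reactants: 26 methyl (3S,5R)-8-methyl-2-methylidene-3-{2-[(1S,2R,4S)-1-methyl-2-(prop-1-en-2-yl)-4-vinylcyclobutyl]ethyl}-5-{1-[(trifluoromethanesulfonyl)oxy]ethenyl}non-7-enoate
Product: 29 2-[(1S,4S,6R,10R,12R)-1-methyl-7-methylidene-6-(3-methylbut-2-en-1-yl)-12-(prop-1-en-2-yl)bicyclo[8.2.0]dodecan-4-yl]prop-2-enoic acid, via alkylborane 27 (not isolated), via macrocyclic methyl ester 28 (not isolated)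
Conditions: 9-BBN (1.2 equiv), THF, 0 → 25 °C; then PdCl2(dppf) (10 mol %), AsPh3, Cs2CO3, DMF/THF/H2O, 50 °C, syringe-pump addition (2 mM); then LiOH, MeOH, 50 °C; aq. HCl
Reagents that add atoms: 9-borabicyclo[3.3.1]nonane (B1C2CCCC1CCC2); lithium hydroxide ([Li+].[OH-])
Why: 9-BBN hydroborates only the monosubstituted vinyl group (anti-Markovnikov), the intramolecular B-alkyl Suzuki–Miyaura coupling with the alkenyl triflate closes the ten-membered ring at high dilution without creating a stereocentre, and hydroxide then saponifies the methyl ester.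

## Compound list

1 | 2-methylcyclopent-2-en-1-one | CC1=CCCC1=O | starting material
2 | vinylmagnesium bromide | C=C[Mg]Br | starting material
3 | methyl bromoacetate | COC(=O)CBr | starting material
4 | bromo{[(3S)-2-methyl-3-vinylcyclopent-1-en-1-yl]oxy}magnesium (magnesium enolate) | C=C[C@@H]1CCC(O[Mg]Br)=C1C | intermediate
5 | methyl 2-[(1S,5S)-1-methyl-2-oxo-5-vinylcyclopentyl]acetate | C=C[C@@H]1CCC(=O)[C@@]1(C)CC(=O)OC | intermediate
6 | methyl 2-[(1S,5S)-1-methyl-2-oxo-3-(trifluoroacetyl)-5-vinylcyclopentyl]acetate (C3 epimers/enol) | C=C[C@@H]1CC(C(=O)C(F)(F)F)C(=O)[C@@]1(C)CC(=O)OC | intermediate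
7 | methyl 2-[(1S,5S)-3-diazo-1-methyl-2-oxo-5-vinylcyclopentyl]acetate | C=C[C@@H]1CC(=[N+]=[N-])C(=O)[C@@]1(C)CC(=O)OC | intermediate
8 | methyl 2-[(1S,4S)-1-methyl-2-(oxomethylidene)-4-vinylcyclobutyl]acetate (cyclobutylidene ketene) | C=C[C@@H]1CC(=C=O)[C@@]1(C)CC(=O)OC | intermediate
9 | lithium 1-[(2S,3S)-2-(2-methoxy-2-oxoethyl)-2-methyl-3-vinylcyclobutylidene]ethan-1-olate | C=C[C@@H]1CC(=C(C)O[Li])[C@@]1(C)CC(=O)OC | intermediate
10 | methyl 2-[(1S,2S,4S)-2-acetyl-1-methyl-4-vinylcyclobutyl]acetate | C=C[C@@H]1C[C@H](C(C)=O)[C@@]1(C)CC(=O)OC | intermediate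
11 | methyl 2-[(1S,2R,4S)-1-methyl-2-(prop-1-en-2-yl)-4-vinylcyclobutyl]acetate | C=C[C@@H]1C[C@H](C(C)=C)[C@@]1(C)CC(=O)OC | intermediate
12 | 2-[(1S,2R,4S)-1-methyl-2-(prop-1-en-2-yl)-4-vinylcyclobutyl]ethan-1-ol | C=C[C@@H]1C[C@H](C(C)=C)[C@@]1(C)CCO | intermediate
13 | (1S,2R,4S)-1-(2-iodoethyl)-1-methyl-2-(prop-1-en-2-yl)-4-vinylcyclobutane | C=C[C@@H]1C[C@H](C(C)=C)[C@@]1(C)CCI | intermediate
14 | 5-methylhex-4-enal | CC(C)=CCCC=O | starting material
15 | but-3-en-2-one | CC(=O)C=C | starting material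
16 | (2S)-5-methyl-2-(3-oxobutyl)hex-4-enal | O=C[C@H](CC=C(C)C)CCC(C)=O | intermediate
17 | (4S)-4-(3-methylbut-2-en-1-yl)cyclohex-2-en-1-one | O=C1C=C[C@H](CC=C(C)C)CC1 | intermediate
18 | (4R,6R)-4-(3-methylbut-2-en-1-yl)-6-{2-[(1S,2R,4S)-1-methyl-2-(prop-1-en-2-yl)-4-vinylcyclobutyl]ethyl}cyclohex-2-en-1-one (trans epimer) | C=C[C@@H]2C[C@H](C(=C)C)[C@@]2(C)CC[C@H]1C(=O)C=C[C@H](CC=C(C)C)C1 | intermediate
19 | (4R,6S)-4-(3-methylbut-2-en-1-yl)-6-{2-[(1S,2R,4S)-1-methyl-2-(prop-1-en-2-yl)-4-vinylcyclobutyl]ethyl}cyclohex-2-en-1-one | C=C[C@@H]2C[C@H](C(=C)C)[C@@]2(C)CC[C@@H]1C(=O)C=C[C@H](CC=C(C)C)C1 | intermediate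
20 | (1S,3S,5R,6S)-5-(3-methylbut-2-en-1-yl)-3-{2-[(1S,2R,4S)-1-methyl-2-(prop-1-en-2-yl)-4-vinylcyclobutyl]ethyl}-7-oxabicyclo[4.1.0]heptan-2-one | C=C[C@@H]2C[C@H](C(=C)C)[C@@]2(C)CC[C@@H]1C(=O)[C@H]3O[C@H]3[C@H](CC=C(C)C)C1 | intermediate
21 | N′-tosylhydrazone of epoxy ketone 20 | C=C[C@@H]2C[C@H](C(=C)C)[C@@]2(C)CC[C@@H]1C(=NNS(=O)(=O)c4ccc(C)cc4)[C@H]3O[C@H]3[C@H](CC=C(C)C)C1 | intermediate
22 | (2R,4S)-4-ethynyl-2-(3-methylbut-2-en-1-yl)-6-[(1S,2R,4S)-1-methyl-2-(prop-1-en-2-yl)-4-vinylcyclobutyl]hexanal | C=C[C@@H]1C[C@H](C(C)=C)[C@@]1(C)CC[C@H](C#C)C[C@@H](CC=C(C)C)C=O | intermediate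
23 | (3R,5S)-3-(3-methylbut-2-en-1-yl)-5-{2-[(1S,2R,4S)-1-methyl-2-(prop-1-en-2-yl)-4-vinylcyclobutyl]ethyl}hept-6-yn-2-ol (both C2 epimers) | C=C[C@@H]1C[C@H](C(C)=C)[C@@]1(C)CC[C@H](C#C)C[C@@H](CC=C(C)C)C(C)O | intermediate
24 | (3R,5S)-3-(3-methylbut-2-en-1-yl)-5-{2-[(1S,2R,4S)-1-methyl-2-(prop-1-en-2-yl)-4-vinylcyclobutyl]ethyl}hept-6-yn-2-one | C=C[C@@H]1C[C@H](C(C)=C)[C@@]1(C)CC[C@H](C#C)C[C@@H](CC=C(C)C)C(C)=O | intermediate
25 | methyl (3S,5R)-5-acetyl-8-methyl-2-methylidene-3-{2-[(1S,2R,4S)-1-methyl-2-(prop-1-en-2-yl)-4-vinylcyclobutyl]ethyl}non-7-enoate | C=C[C@@H]1C[C@H](C(C)=C)[C@@]1(C)CC[C@H](C(=C)C(=O)OC)C[C@@H](CC=C(C)C)C(C)=O | intermediate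
26 | methyl (3S,5R)-8-methyl-2-methylidene-3-{2-[(1S,2R,4S)-1-methyl-2-(prop-1-en-2-yl)-4-vinylcyclobutyl]ethyl}-5-{1-[(trifluoromethanesulfonyl)oxy]ethenyl}non-7-enoate | C=C[C@@H]1C[C@H](C(C)=C)[C@@]1(C)CC[C@H](C(=C)C(=O)OC)C[C@@H](CC=C(C)C)C(=C)OS(=O)(=O)C(F)(F)F | intermediate
27 | 9-BBN adduct of 26: the vinyl group has become CH2CH2–B(9-borabicyclo[3.3.1]nonan-9-yl), all stereocentres as in 26 | B1(C2CCCC1CCC2)CC[C@@H]3C[C@H](C(C)=C)[C@@]3(C)CC[C@H](C(=C)C(=O)OC)C[C@@H](CC=C(C)C)C(=C)OS(=O)(=O)C(F)(F)F | intermediate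
28 | methyl 2-[(1S,4S,6R,10R,12R)-1-methyl-7-methylidene-6-(3-methylbut-2-en-1-yl)-12-(prop-1-en-2-yl)bicyclo[8.2.0]dodecan-4-yl]prop-2-enoate | C=C1CC[C@@H]2C[C@H](C(=C)C)[C@@]2(C)CC[C@H](C(=C)C(=O)OC)C[C@H]1CC=C(C)C | intermediate
29 | 2-[(1S,4S,6R,10R,12R)-1-methyl-7-methylidene-6-(3-methylbut-2-en-1-yl)-12-(prop-1-en-2-yl)bicyclo[8.2.0]dodecan-4-yl]prop-2-enoic acid | C=C1CC[C@@H]2C[C@H](C(=C)C)[C@@]2(C)CC[C@H](C(=C)C(=O)O)C[C@H]1CC=C(C)C | target

## Step count and risk

Total step count: 15 (steps 1–6 make iodide 13, step 7 makes enone 17, steps 8–15 join them and finish).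
Longest linear sequence: 14 (steps 1–6, then 8–15).

The three steps most likely to fail:

Step 3 (the proposed Wolff/methyllithium capture). The ketene may dimerise before MeLi is added, or MeLi may touch the ester. The fallback uses known chemistry, sets out from 7 and comes back at 10. Irradiation of 7 in THF containing ethanethiol gives S-ethyl (1S,2S,3S)-2-(2-methoxy-2-oxoethyl)-2-methyl-3-vinylcyclobutane-1-carbothioate F3 (classical Wolff ring contraction with thiol capture). Me2CuLi (Et2O, −78 °C) then converts the thioester into the methyl ketone without touching the methyl ester, and K2CO3/MeOH equilibration gives 10.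

Step 1 (enantioselective vinyl addition with in-flask alkylation to a quaternary centre). The ee with a vinyl nucleophile or the enolate alkylation may be poor. The fallback sets out from 1 and comes back at 5. Rhodium-catalysed asymmetric 1,4-addition of potassium vinyltrifluoroborate ([Rh(cod)Cl]2, BINAP, Et3N, toluene/H2O) gives (3S)-2-methyl-3-vinylcyclopentan-1-one F1. Me3SiCl/NaI/Et3N in MeCN gives the more substituted silyl enol ether trimethyl{[(3S)-2-methyl-3-vinylcyclopent-1-en-1-yl]oxy}silane F2. MeLi regenerates the lithium enolate, which 3 alkylates anti to the vinyl group to give 5.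

Step 15 (ten-membered ring closure by B-alkyl Suzuki coupling). Oligomerisation or slow reductive elimination to the strained ring may dominate. The fallback changes the ring-closing reaction to a carbonyl addition, sets out from 26 and comes back at 28, which is then saponified as in step 15. Hydroboration of 26 with 9-BBN and oxidation with NaBO3·4H2O gives the primary alcohol in which the vinyl group of 26 has become CH2CH2OH, F4. Dess–Martin oxidation gives the corresponding aldehyde F5. Intramolecular Nozaki–Hiyama–Kishi coupling of the alkenyl triflate with the aldehyde (CrCl2, NiCl2 cat., DMSO/THF, high dilution) gives the macrocyclic allylic alcohol, the 8-hydroxy derivative of 28, F6. ClCO2Me/pyridine gives its methyl carbonate F7. Formate reduction through the π-allyl palladium complex (Pd(OAc)2, PBu3, HCO2NH4, dioxane, 80 °C), with hydride delivered to the ring terminus, gives 28.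

## Further compounds

F1 | step 1 | (3S)-2-methyl-3-vinylcyclopentan-1-one (C2 epimers) | C=C[C@@H]1CCC(=O)C1C
F2 | step 1 | trimethyl{[(3S)-2-methyl-3-vinylcyclopent-1-en-1-yl]oxy}silane | C=C[C@@H]1CCC(O[Si](C)(C)C)=C1C
F3 | step 3 | S-ethyl (1S,2S,3S)-2-(2-methoxy-2-oxoethyl)-2-methyl-3-vinylcyclobutane-1-carbothioate | C=C[C@@H]1C[C@H](C(=O)SCC)[C@@]1(C)CC(=O)OC
F4 | step 15 | primary alcohol: 26 with the vinyl group converted into CH2CH2OH | OCC[C@@H]1C[C@H](C(C)=C)[C@@]1(C)CC[C@H](C(=C)C(=O)OC)C[C@@H](CC=C(C)C)C(=C)OS(=O)(=O)C(F)(F)F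
F5 | step 15 | aldehyde: 26 with the vinyl group converted into CH2CHO | O=CC[C@@H]1C[C@H](C(C)=C)[C@@]1(C)CC[C@H](C(=C)C(=O)OC)C[C@@H](CC=C(C)C)C(=C)OS(=O)(=O)C(F)(F)F
F6 | step 15 | macrocyclic allylic alcohol: 8-hydroxy derivative of 28 (both C8 epimers) | C=C1C(O)C[C@@H]2C[C@H](C(=C)C)[C@@]2(C)CC[C@H](C(=C)C(=O)OC)C[C@H]1CC=C(C)C
F7 | step 15 | methyl carbonate of F6 | C=C1C(OC(=O)OC)C[C@@H]2C[C@H](C(=C)C)[C@@]2(C)CC[C@H](C(=C)C(=O)OC)C[C@H]1CC=C(C)C
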